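Remark on the chemistry: the configuration is taken as drawn, (2R,4S), which places the C2 methyl group and the C4 naphthyl group on opposite faces of the pyran ring (2,4-trans); the route is built for this isomer.

## Analysis of the target

Cladonaphchrom A (22) is a chroman: an aromatic ring A (C4a, C5, C6, C7, C8, C8a) fused to a dihydropyran ring (O1, C2, C3, C4), with a free phenol at C5, a methyl group at C2 and a 4,5-dimethoxynaphthalen-1-yl group at C4. The two stereocentres, C2 (R) and C4 (S), are 1,3-related across the pyran ring and trans, so one substituent must be axial and 22 is not the thermodynamically preferred diastereomer. The sensitive parts are the doubly benzylic C4–H, the very electron-rich peri-dimethoxynaphthalene (easily oxidised or attacked by electrophiles) and the free phenol. The difficulty is twofold. Ring A is 1,2,3-trisubstituted, with C4a wedged between the oxygen-bearing C5 and C8a and carrying a tertiary diarylmethine carbon, a position that electrophilic substitution on a 1,3-dioxygenated benzene avoids. The trans relation of C2 and C4 also cannot be reached by equilibration. The strategy rests on the O–C8a–C4a(–C4)–C5–O array of ring A: this is the pattern formed when a vinylketene and an oxygen-substituted alkyne are joined, so ring A can be built last around a C4 centre that is already in place. Once ring A carries two free hydroxyl groups these are equivalent, so closing the pyran at O1–C2 needs no differentiation of the two oxygens.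

## Retrosynthetic reasoning

The O1–C2 bond is cut first. Forward, triol 21 closes to 22 by an intramolecular redox dehydration (Mitsunobu) in which a phenol oxygen displaces the activated secondary hydroxyl with inversion. Cutting here, and not at C4–C4a or C3–C4, lets C2 come from a chiral-pool carbinol and makes the trans relation the result of a stereospecific SN2 event. The two phenols of 21 interchange by rotation about the C4–C4a bond, so either one gives 22.

Triol 21 is traced to 20, in which the side-chain hydroxyl and one phenol carry triisopropylsilyl groups. These are the groups the earlier steps leave behind, and one fluoride treatment removes both.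

Ring A of 20 is taken apart at C4a–C8a, C5–C6 and C8–C8a, giving siloxyalkyne 12 and cyclobutenone 15 as a four-carbon vinylketene source. This disconnection places the side chain between the two oxygens by construction, so no substitution at the hindered position of a preformed arene is needed. It also moves all stereochemistry into an acyclic alkyne. The forward reaction must join the components with one regiochemistry and leave both centres untouched, which neutral thermolysis allows.

In 12 the C≡C–O unit is cut back to a lactone carbonyl plus one carbon, leading to cis-lactone 8. The forward ynolate rearrangement moves C3 of 8 onto the new carbon with retention, and opening the lactone frees the C5 oxygen, so one silylation caps both oxygens. The new carbon becomes C4a and the former carbonyl carbon becomes an oxygen-bearing carbon of ring A.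

Lactone 8 is the C3 epimer-corrected form of 6, and 6 is cut at the C3–aryl bond into bromide 2 and (S)-γ-valerolactone 3. This takes the C2 stereocentre of 22 from 3 unchanged. The C3 centre forms without control in the arylation and is then set by protonation of the planar enolate on the face away from the C5 methyl group.

Bromide 2 comes from 1 by electrophilic bromination at the position para to a methoxy group. Cyclobutenone 15 comes from acid 13 through bromide 14.

## Alternatives that were turned down

Alternative 1: The pyran oxygen is introduced by oxygen insertion, disconnecting O1–C8a (and with it the ester link O1–C2) back to the 3-arylindanone A2, (3S)-4-(benzyloxy)-3-(4,5-dimethoxynaphthalen-1-yl)-2,3-dihydro-1H-inden-1-one. Forward, a peracid adds to the ketone of A2 and the aryl carbon migrates to oxygen, expanding the five-membered ring to the dihydrocoumarin A1, (4S)-5-(benzyloxy)-4-(4,5-dimethoxynaphthalen-1-yl)chroman-2-one.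
- For: aryl migrates ahead of a primary alkyl group in such ketones, and the migration leaves C4 untouched. The C4 centre of A2 could be set with absolute control by a catalytic asymmetric arylation, which is stronger than the substrate-controlled protonation of step 3.
- Against: the oxidant meets the peri-dimethoxynaphthalene, the most easily oxidised part of the molecule, so chemoselectivity of the key step is doubtful. A1 has a carbonyl where 22 has the C2 methyl stereocentre, so reduction to a lactol, ionisation and C-methylation must follow, and the trans outcome then depends on 1,3-induction in an oxocarbenium ion. A2 places an aryl group beside a flanking alkoxy substituent and is not trivial to assemble. A benzyl ether must be removed at the end.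
- Comparison: the chosen route takes C2 from the chiral pool, fixes the trans relation by SN2 inversion, and uses no oxidant in its key step.

Alternative 2: C3–C4 and O1–C2 are disconnected together as a hetero-Diels–Alder reaction. A chiral phosphoric acid would dehydrate the racemic diaryl carbinol A4, 2-[(4,5-dimethoxynaphthalen-1-yl)(hydroxy)methyl]benzene-1,3-diol, to the ortho-quinone methide A5. This adds ethyl vinyl ether A6 to give the 2,4-cis acetal A3, (2R,4S)-4-(4,5-dimethoxynaphthalen-1-yl)-2-ethoxychroman-5-ol.
- For: this is the shortest way to the chroman skeleton and is clearly better in step economy. Ring A is bought with its 1,2,3-pattern, and C4 is set by a catalyst.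
- Against: A3 carries an ethoxy group, not a methyl group, at C2. Replacing it again goes through an oxocarbenium ion whose trans-selective methylation is an uncertain 1,3-induction. The cation behind A5 is stabilised by the para-methoxynaphthyl group as well as by the phenol oxygen, so it should be long-lived and only loosely paired with the chiral anion, which puts both its reactivity towards A6 and the enantiocontrol in doubt.
- Comparison: the chosen strategy is longer, but each stereochemical element is tied to a chiral-pool atom or a stereospecific event, and the crowded ring A is formed regiospecifically.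

Alternative 3: C3–C4 is disconnected as an alkylation. A strong lithium amide base would remove the doubly benzylic proton of A8, 1-[2-{[(2R)-1-chloropropan-2-yl]oxy}-6-(methoxymethoxy)benzyl]-4,5-dimethoxynaphthalene. The diarylmethyl anion then displaces the primary chloride in a 6-exo-tet closure to give A7, (2R,4S)-4-(4,5-dimethoxynaphthalen-1-yl)-5-(methoxymethoxy)-2-methylchromane.
- For: the route is short; ring A and the C2 centre are purchased, and the C2–O bond is made without touching the stereocentre. On step count it is as strong as or stronger than the chosen route.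
- Against: C4 is created with no real control element, only 1,3-induction from the C2 methyl group in an early transition state. The product keeps an acidic C4–H, so equilibration by the base would drift towards the 2,4-cis (diequatorial) isomer, which is the wrong one. Elimination of HCl and ring metalation directed by the acetal compete.
- Comparison: the chosen strategy fixes both centres before ring closure and obtains the trans relation from an inversion, not from a selectivity that runs against thermodynamics.

Key step: step 7

## Route

Step 1
Reactants: 1 1,8-dimethoxynaphthalene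
Product: 2 4-bromo-1,8-dimethoxynaphthalene
Conditions: NBS (1.0 equiv), MeCN, 0 °C to rt
Reagents that add atoms: N-bromosuccinimide, O=C1CCC(=O)N1Br
Why: Electrophilic aromatic bromination; the position para to a methoxy group (C4) is the most nucleophilic and least hindered site of the peri-dimethoxynaphthalene, and one equivalent of NBS in a polar solvent should stop at the monobromide.

Step 2
Reactants: 3 (S)-γ-valerolactone; 2 4-bromo-1,8-dimethoxynaphthalene
Product: 6 (5S)-3-(4,5-dimethoxynaphthalen-1-yl)-5-methyloxolan-2-one (C3 epimer mixture), via lithium enolate 4 (not isolated), via chlorozinc enolate 5 (not isolated)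
Conditions: 3 (1.5 equiv), LiN(SiMe3)2, THF, −78 °C; ZnCl2, −78 to 0 °C; then 2, Pd(OAc)2 (3 mol %), SPhos (6 mol %), THF, 50 °C
Reagents that add atoms: none
Why: Negishi-type α-arylation of an ester zinc enolate: Pd(OAc)2 is reduced in the flask to zerovalent palladium, which inserts into the C–Br bond of 2, the zinc enolate transmetalates and reductive elimination forms the C3–aryl bond; the mild zinc enolate should suppress self-condensation of the lactone and a second arylation. C5 is not involved and keeps its S configuration; C3 forms as a mixture that step 3 corrects.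

Step 3
Reactants: 6 (5S)-3-(4,5-dimethoxynaphthalen-1-yl)-5-methyloxolan-2-one (C3 epimer mixture)
Product: 8 (3S,5S)-3-(4,5-dimethoxynaphthalen-1-yl)-5-methyloxolan-2-one (cis), via lithium enolate 7 (not isolated)
Conditions: LiN(SiMe3)2 (1.1 equiv), THF, −78 °C; 2,6-di-tert-butyl-4-methylphenol (1.5 equiv), −78 °C; then H2O
Reagents that add atoms: none
Why: Kinetic protonation of a lactone enolate: both epimers converge on the planar enolate 7, and the bulky phenol should deliver the proton to the face opposite the C5 methyl group, which leaves the aryl group cis to the methyl group (3S). The cis isomer is also expected to be the more stable one, so the separated minor epimer can be returned to the same operation.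

Step 4
Reactants: 8 (3S,5S)-3-(4,5-dimethoxynaphthalen-1-yl)-5-methyloxolan-2-one (cis)
Product: 12 triisopropyl{[(3S,5S)-3-(4,5-dimethoxynaphthalen-1-yl)-5-(triisopropylsilyloxy)hex-1-yn-1-yl]oxy}silane, via lithium lactolate adduct 9 (not isolated), via dilithium dibromo enolate 10 (not isolated), via dilithium ynolate 11 (not isolated)
Conditions: CH2Br2 (2.2 equiv), lithium 2,2,6,6-tetramethylpiperidide (2.0 equiv), THF, −78 °C; add 8; LiN(SiMe3)2, −78 °C; n-BuLi, −78 °C to rt; i-Pr3SiOTf (excess), −78 to 0 °C
Reagents that add atoms: dibromomethane, BrCBr; triisopropylsilyl trifluoromethanesulfonate, CC(C)[Si](OS(=O)(=O)C(F)(F)F)(C(C)C)C(C)C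
Why: Kowalski ynolate formation followed by O-silylation: dibromomethyllithium adds to the lactone carbonyl to give 9, the amide base converts it into the ring-opened enolate 10, and bromine–lithium exchange triggers a 1,2-shift of the C3 carbon (with retention) and loss of LiBr to give ynolate 11, whose two oxygens are capped by the bulky silyl triflate. Dibromomethane is kept in excess over the piperidide so that no free amide base meets the acidic C3–H of 8; once 10 has formed, that proton is no longer acidic.

Step 5
Reactants: 13 3-oxocyclobutanecarboxylic acid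
Product: 14 3-bromocyclobutanone
Conditions: HgO, Br2, MgSO4, CH2Cl2, reflux
Reagents that add atoms: bromine, BrBr
Why: Hunsdiecker bromodecarboxylation in the Cristol–Firth form: the mercuric carboxylate is converted by bromine into an acyl hypobromite, which loses CO2 by a radical chain and gives the bromide.

Step 6
Reactants: 14 3-bromocyclobutanone
Product: 15 cyclobutenone
Conditions: n-Bu3N, rt, reduced pressure, product distilled into a −78 °C trap; stored cold as a toluene solution
Reagents that add atoms: none
Why: Base-induced β-elimination of HBr from a β-bromo ketone; the volatile enone is removed from the amine as it forms, which limits its polymerisation.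

Step 7
Reactants: 12 triisopropyl{[(3S,5S)-3-(4,5-dimethoxynaphthalen-1-yl)-5-(triisopropylsilyloxy)hex-1-yn-1-yl]oxy}silane; 15 cyclobutenone
Product: 20 2-[(1S,3S)-1-(4,5-dimethoxynaphthalen-1-yl)-3-(triisopropylsilyloxy)butyl]-3-(triisopropylsilyloxy)phenol, via vinylketene 16 (not isolated), via vinylcyclobutenone adduct 17 (not isolated), via dienylketene 18 (not isolated), via cyclohexadienone tautomer 19 (not isolated)
Conditions: 15 (2.5 equiv, slow addition), toluene, 80 °C, then 110 °C, sealed vessel
Reagents that add atoms: none
Why: Heating opens 15 by a 4π-electrocyclic ring opening to vinylketene 16. The electron-rich alkyne 12 adds across the ketene C=C bond in a [2+2] cycloaddition in which its nucleophilic carbon (the one carrying the side chain, β to oxygen) bonds to the ketene carbonyl carbon (the future C4a–C8a bond) and its oxygen-bearing carbon bonds to the ketene α-carbon (C5–C6), giving 17. A second 4π opening gives dienylketene 18; only the isomer with the vinyl group cis to the ketene can go on, the other reverts to 17. Ring A is closed by a thermal disrotatory 6π-electrocyclisation of 18 (C8–C8a) to 19, which enolises to the aromatic 20. The closest known reaction is the Danheiser benzannulation of cyclobutenones with siloxyalkynes to 3-siloxyphenols. No stereocentre is created, since the sp3 ring carbon of 17 becomes aromatic, and the two existing centres are spectators because no acid or base touches the propargylic C–H. The selectivity needed is the regiochemistry of the ketene–alkyne union, which the polarisation of the ynol ether secures and which places the side chain between the two oxygens. Slow addition of excess 15 keeps the concentration of 16 low so that capture by 12 can outrun ketene oligomerisation.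

Step 8
Reactants: 20 2-[(1S,3S)-1-(4,5-dimethoxynaphthalen-1-yl)-3-(triisopropylsilyloxy)butyl]-3-(triisopropylsilyloxy)phenol
Product: 21 2-[(1S,3S)-1-(4,5-dimethoxynaphthalen-1-yl)-3-hydroxybutyl]benzene-1,3-diol
Conditions: Bu4NF (3 equiv), THF, 0 °C to 40 °C; aqueous work-up
Reagents that add atoms: none
Why: Fluoride-induced cleavage of silyl ethers; the aryl silyl ether should fall quickly and the secondary alkyl triisopropylsilyl ether on gentle warming, and neither stereocentre is touched.

Step 9
Reactants: 21 2-[(1S,3S)-1-(4,5-dimethoxynaphthalen-1-yl)-3-hydroxybutyl]benzene-1,3-diol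
Product: 22 (2R,4S)-4-(4,5-dimethoxynaphthalen-1-yl)-2-methylchroman-5-ol (cladonaphchrom A)
Conditions: PPh3 (1.5 equiv), diisopropyl azodicarboxylate (1.5 equiv), THF (0.01 M), 0 °C to rt
Reagents that add atoms: none
Why: Intramolecular Mitsunobu etherification: the secondary alcohol is activated as an alkoxyphosphonium ion and a phenoxide displaces it in a 6-exo-tet SN2 closure with inversion, turning the S carbinol into C2 (R) and giving the 2,4-trans chroman. The two phenols are equivalent, so the position of closure is not an issue, and dilution favours ring closure over intermolecular ether formation.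

## Compound list

1 | 1,8-dimethoxynaphthalene | COc1cccc2cccc(OC)c12 | starting material
2 | 4-bromo-1,8-dimethoxynaphthalene | COc1cccc2c(Br)ccc(OC)c12 | intermediate
3 | (S)-γ-valerolactone, (5S)-5-methyloxolan-2-one | C[C@H]1CCC(=O)O1 | starting material
4 | lithium (5S)-5-methyl-4,5-dihydrofuran-2-olate | C[C@H]1CC=C([O-])O1.[Li+] | intermediate (not isolated)
5 | chloro[(5S)-5-methyl-4,5-dihydrofuran-2-olato]zinc | C[C@H]1CC=C(O[Zn]Cl)O1 | intermediate (not isolated)
6 | (5S)-3-(4,5-dimethoxynaphthalen-1-yl)-5-methyloxolan-2-one, C3 epimer mixture | COc1cccc2c(C3C[C@H](C)OC3=O)ccc(OC)c12 | intermediate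
7 | lithium (5S)-3-(4,5-dimethoxynaphthalen-1-yl)-5-methyl-4,5-dihydrofuran-2-olate | COc1cccc2c(C3=C([O-])O[C@@H](C)C3)ccc(OC)c12.[Li+] | intermediate (not isolated)
8 | (3S,5S)-3-(4,5-dimethoxynaphthalen-1-yl)-5-methyloxolan-2-one (cis) | COc1cccc2c([C@@H]3C[C@H](C)OC3=O)ccc(OC)c12 | intermediate
9 | lithium (3S,5S)-2-(dibromomethyl)-3-(4,5-dimethoxynaphthalen-1-yl)-5-methyloxolan-2-olate, C2 epimers | COc1cccc2c([C@@H]3C[C@H](C)OC3([O-])C(Br)Br)ccc(OC)c12.[Li+] | intermediate (not isolated)
10 | dilithium (3S,5S)-1,1-dibromo-3-(4,5-dimethoxynaphthalen-1-yl)hex-1-ene-2,5-bis(olate) | COc1cccc2c([C@H](C[C@H](C)[O-])C([O-])=C(Br)Br)ccc(OC)c12.[Li+].[Li+] | intermediate (not isolated)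
11 | dilithium (3S,5S)-3-(4,5-dimethoxynaphthalen-1-yl)hex-1-yne-1,5-bis(olate) | COc1cccc2c([C@H](C[C@H](C)[O-])C#C[O-])ccc(OC)c12.[Li+].[Li+] | intermediate (not isolated)
12 | triisopropyl{[(3S,5S)-3-(4,5-dimethoxynaphthalen-1-yl)-5-(triisopropylsilyloxy)hex-1-yn-1-yl]oxy}silane | COc1cccc2c([C@H](C[C@H](C)O[Si](C(C)C)(C(C)C)C(C)C)C#CO[Si](C(C)C)(C(C)C)C(C)C)ccc(OC)c12 | intermediate
13 | 3-oxocyclobutanecarboxylic acid | O=C1CC(C(=O)O)C1 | starting material
14 | 3-bromocyclobutanone | O=C1CC(Br)C1 | intermediate
15 | cyclobutenone | O=C1C=CC1 | intermediate
16 | buta-1,3-dien-1-one (vinylketene) | C=CC=C=O | intermediate (not isolated)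
17 | 2-[(1S,3S)-1-(4,5-dimethoxynaphthalen-1-yl)-3-(triisopropylsilyloxy)butyl]-3-(triisopropylsilyloxy)-4-vinylcyclobut-2-en-1-one, C4 epimers | COc1cccc2c([C@H](C[C@H](C)O[Si](C(C)C)(C(C)C)C(C)C)C3=C(O[Si](C(C)C)(C(C)C)C(C)C)C(C=C)C3=O)ccc(OC)c12 | intermediate (not isolated)
18 | (3E)-2-[(1S,3S)-1-(4,5-dimethoxynaphthalen-1-yl)-3-(triisopropylsilyloxy)butyl]-3-(triisopropylsilyloxy)hexa-1,3,5-trien-1-one | COc1cccc2c([C@H](C[C@H](C)O[Si](C(C)C)(C(C)C)C(C)C)C(=C=O)\C(O[Si](C(C)C)(C(C)C)C(C)C)=C/C=C)ccc(OC)c12 | intermediate (not isolated)
19 | 2-[(1S,3S)-1-(4,5-dimethoxynaphthalen-1-yl)-3-(triisopropylsilyloxy)butyl]-3-(triisopropylsilyloxy)cyclohexa-2,4-dien-1-one | COc1cccc2c([C@H](C[C@H](C)O[Si](C(C)C)(C(C)C)C(C)C)C3=C(O[Si](C(C)C)(C(C)C)C(C)C)C=CCC3=O)ccc(OC)c12 | intermediate (not isolated)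
20 | 2-[(1S,3S)-1-(4,5-dimethoxynaphthalen-1-yl)-3-(triisopropylsilyloxy)butyl]-3-(triisopropylsilyloxy)phenol | COc1cccc2c([C@H](C[C@H](C)O[Si](C(C)C)(C(C)C)C(C)C)c3c(O)cccc3O[Si](C(C)C)(C(C)C)C(C)C)ccc(OC)c12 | intermediate
21 | 2-[(1S,3S)-1-(4,5-dimethoxynaphthalen-1-yl)-3-hydroxybutyl]benzene-1,3-diol | COc1cccc2c([C@H](C[C@H](C)O)c3c(O)cccc3O)ccc(OC)c12 | intermediate
22 | (2R,4S)-4-(4,5-dimethoxynaphthalen-1-yl)-2-methylchroman-5-ol, cladonaphchrom A | COc1cccc2c([C@@H]3C[C@@H](C)Oc4cccc(O)c43)ccc(OC)c12 | target

## Step count and least certain steps

Total step count: 9. Longest linear sequence: 7 steps (steps 1, 2, 3, 4, 7, 8, 9 from 1); the cyclobutenone branch (steps 5 and 6) joins at step 7.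

Step 7 (key step). The most likely failure is oligomerisation of the unsubstituted vinylketene, or polymerisation of 15 itself, before the ketene is captured by the hindered alkyne. The cascade may also stall at the four-membered adduct 17, or the new phenol may be acylated by excess ketene. The parent vinylketene has no substituent to slow its self-reaction. The fallback sets out from 12 and returns at 20, and generates the vinylketene photochemically instead of thermally. Methyl vinyl ketone is trifluoroacetylated through its kinetic enolate (LiN(SiMe3)2, 2,2,2-trifluoroethyl trifluoroacetate) to 1,1,1-trifluorohex-5-ene-2,4-dione F1. Detrifluoroacetylative diazo transfer (methanesulfonyl azide, Et3N) gives 1-diazobut-3-en-2-one F2. Irradiation of F2 with 12 at room temperature triggers a Wolff rearrangement to 16, which is trapped as it forms at low stationary concentration. Brief heating then carries 17 through to 20.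

Step 4. The most likely failure is proton transfer from the acidic C3–H of 8 (α to the carbonyl and benzylic) to dibromomethyllithium in competition with carbonyl addition. This would return lactone with a scrambled C3 centre. Incomplete silylation of the hindered secondary alkoxide is a second concern. The fallback sets out from 8 and returns at 12, and avoids a basic carbanion at the lactone stage. Reduction with i-Bu2AlH at −78 °C gives the lactol (3S,5S)-3-(4,5-dimethoxynaphthalen-1-yl)-5-methyloxolan-2-ol F3. The preformed ylide Ph3P=CBr2 converts its open hydroxy aldehyde form into (2S,4R)-6,6-dibromo-4-(4,5-dimethoxynaphthalen-1-yl)hex-5-en-2-ol F4 (the descriptor at the aryl-bearing carbon changes only because the priorities change). Silylation with i-Pr3SiOTf and 2,6-lutidine gives {[(2S,4R)-6,6-dibromo-4-(4,5-dimethoxynaphthalen-1-yl)hex-5-en-2-yl]oxy}triisopropylsilane F5. Two equivalents of n-BuLi convert F5 into the lithium acetylide [(3R,5S)-3-(4,5-dimethoxynaphthalen-1-yl)-5-(triisopropylsilyloxy)hex-1-yn-1-yl]lithium F6. In the same flask LiOOt-Bu oxidises F6 to lithium (3S,5S)-3-(4,5-dimethoxynaphthalen-1-yl)-5-(triisopropylsilyloxy)hex-1-yn-1-olate F7, and i-Pr3SiOTf silylates F7 on oxygen to give 12.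

Step 2. The most likely failures are slow coupling of the electron-rich, peri-hindered bromide, a second arylation of the more acidic product, and self-condensation of the lactone enolate. The fallback sets out from 1 and returns at 6, and replaces the cross-coupling by electrophilic substitution and an epoxide opening. Friedel–Crafts acylation of 1 with ethyl chlorooxoacetate and AlCl3 at the same para position gives ethyl (4,5-dimethoxynaphthalen-1-yl)(oxo)acetate F8. Ionic hydrogenation (Et3SiH, CF3CO2H) removes the ketone oxygen to give ethyl (4,5-dimethoxynaphthalen-1-yl)acetate F9, and saponification with LiOH gives (4,5-dimethoxynaphthalen-1-yl)acetic acid F10. Its dianion (two equivalents of LiN(i-Pr)2) opens (S)-2-methyloxirane at the CH2 terminus to give (4S)-2-(4,5-dimethoxynaphthalen-1-yl)-4-hydroxypentanoic acid F11. F11 lactonises with TsOH in toluene to 6.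

Step 3. The most likely failure is poor facial selectivity in the protonation, because a methyl group two atoms away is a small directing element. The thermodynamic preference for the cis isomer is expected to be modest as well. The fallback sets out from 6 and returns at 8, and replaces protonation by hydrogen delivery to an alkene. Enolate 7 is trapped with PhSeBr to give (5S)-3-(4,5-dimethoxynaphthalen-1-yl)-5-methyl-3-(phenylselanyl)oxolan-2-one F12. Oxidation with H2O2 and syn elimination give the butenolide (5S)-3-(4,5-dimethoxynaphthalen-1-yl)-5-methylfuran-2(5H)-one F13, which must be kept away from base so that C5 is not lost. Hydrogenation over Rh/Al2O3 adds both hydrogens from the face opposite the C5 methyl group and should give 8.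

Step 9. The most likely failures are elimination of the activated secondary alcohol to an alkene and intermolecular etherification, because the nucleophilic phenols flank a very bulky substituent. The fallback sets out from 21 and returns at 22, and separates activation from displacement. The phenols are acetylated selectively (Ac2O, aqueous NaOH, 0 °C) to give 2-[(1S,3S)-1-(4,5-dimethoxynaphthalen-1-yl)-3-hydroxybutyl]-1,3-phenylene diacetate F14. Mesylation (MsCl, Et3N) gives (2S,4S)-4-(2,6-diacetoxyphenyl)-4-(4,5-dimethoxynaphthalen-1-yl)butan-2-yl methanesulfonate F15. K2CO3 in MeOH then removes the acetates, and the phenoxide displaces the mesylate with inversion to give 22.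

## Further compounds

F1 | step 7 | 1,1,1-trifluorohex-5-ene-2,4-dione | C=CC(=O)CC(=O)C(F)(F)F
F2 | step 7 | 1-diazobut-3-en-2-one | C=CC(=O)C=[N+]=[N-]
F3 | step 4 | (3S,5S)-3-(4,5-dimethoxynaphthalen-1-yl)-5-methyloxolan-2-ol, anomer mixture | COc1cccc2c([C@@H]3C[C@H](C)OC3O)ccc(OC)c12
F4 | step 4 | (2S,4R)-6,6-dibromo-4-(4,5-dimethoxynaphthalen-1-yl)hex-5-en-2-ol | COc1cccc2c([C@H](C[C@H](C)O)C=C(Br)Br)ccc(OC)c12
F5 | step 4 | {[(2S,4R)-6,6-dibromo-4-(4,5-dimethoxynaphthalen-1-yl)hex-5-en-2-yl]oxy}triisopropylsilane | COc1cccc2c([C@H](C[C@H](C)O[Si](C(C)C)(C(C)C)C(C)C)C=C(Br)Br)ccc(OC)c12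
F6 | step 4 | [(3R,5S)-3-(4,5-dimethoxynaphthalen-1-yl)-5-(triisopropylsilyloxy)hex-1-yn-1-yl]lithium | COc1cccc2c([C@H](C[C@H](C)O[Si](C(C)C)(C(C)C)C(C)C)C#C[Li])ccc(OC)c12
F7 | step 4 | lithium (3S,5S)-3-(4,5-dimethoxynaphthalen-1-yl)-5-(triisopropylsilyloxy)hex-1-yn-1-olate | COc1cccc2c([C@H](C[C@H](C)O[Si](C(C)C)(C(C)C)C(C)C)C#C[O-])ccc(OC)c12.[Li+]
F8 | step 2 | ethyl (4,5-dimethoxynaphthalen-1-yl)(oxo)acetate | COc1cccc2c(C(=O)C(=O)OCC)ccc(OC)c12
F9 | step 2 | ethyl (4,5-dimethoxynaphthalen-1-yl)acetate | COc1cccc2c(CC(=O)OCC)ccc(OC)c12
F10 | step 2 | (4,5-dimethoxynaphthalen-1-yl)acetic acid | COc1cccc2c(CC(=O)O)ccc(OC)c12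
F11 | step 2 | (4S)-2-(4,5-dimethoxynaphthalen-1-yl)-4-hydroxypentanoic acid, C2 epimers | COc1cccc2c(C(C[C@H](C)O)C(=O)O)ccc(OC)c12
F12 | step 3 | (5S)-3-(4,5-dimethoxynaphthalen-1-yl)-5-methyl-3-(phenylselanyl)oxolan-2-one, C3 epimers | COc1cccc2c(C3([Se]c4ccccc4)C[C@H](C)OC3=O)ccc(OC)c12
F13 | step 3 | (5S)-3-(4,5-dimethoxynaphthalen-1-yl)-5-methylfuran-2(5H)-one | COc1cccc2c(C3=C[C@H](C)OC3=O)ccc(OC)c12
F14 | step 9 | 2-[(1S,3S)-1-(4,5-dimethoxynaphthalen-1-yl)-3-hydroxybutyl]-1,3-phenylene diacetate | COc1cccc2c([C@H](C[C@H](C)O)c3c(OC(C)=O)cccc3OC(C)=O)ccc(OC)c12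
F15 | step 9 | (2S,4S)-4-(2,6-diacetoxyphenyl)-4-(4,5-dimethoxynaphthalen-1-yl)butan-2-yl methanesulfonate | COc1cccc2c([C@H](C[C@H](C)OS(C)(=O)=O)c3c(OC(C)=O)cccc3OC(C)=O)ccc(OC)c12
A1 | alternative 1 | (4S)-5-(benzyloxy)-4-(4,5-dimethoxynaphthalen-1-yl)chroman-2-one | COc1cccc2c([C@@H]3CC(=O)Oc4cccc(OCc5ccccc5)c43)ccc(OC)c12
A2 | alternative 1 | (3S)-4-(benzyloxy)-3-(4,5-dimethoxynaphthalen-1-yl)-2,3-dihydro-1H-inden-1-one | COc1cccc2c([C@@H]3CC(=O)c4cccc(OCc5ccccc5)c43)ccc(OC)c12
A3 | alternative 2 | (2R,4S)-4-(4,5-dimethoxynaphthalen-1-yl)-2-ethoxychroman-5-ol (2,4-cis) | COc1cccc2c([C@@H]3C[C@H](OCC)Oc4cccc(O)c43)ccc(OC)c12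
A4 | alternative 2 | 2-[(4,5-dimethoxynaphthalen-1-yl)(hydroxy)methyl]benzene-1,3-diol (racemic) | COc1cccc2c(C(O)c3c(O)cccc3O)ccc(OC)c12
A5 | alternative 2 | 6-[(4,5-dimethoxynaphthalen-1-yl)methylidene]-5-hydroxycyclohexa-2,4-dien-1-one | COc1cccc2c(C=C3C(=O)C=CC=C3O)ccc(OC)c12
A6 | alternative 2 | ethyl vinyl ether | C=COCC
A7 | alternative 3 | (2R,4S)-4-(4,5-dimethoxynaphthalen-1-yl)-5-(methoxymethoxy)-2-methylchromane | COc1cccc2c([C@@H]3C[C@@H](C)Oc4cccc(OCOC)c43)ccc(OC)c12
A8 | alternative 3 | 1-[2-{[(2R)-1-chloropropan-2-yl]oxy}-6-(methoxymethoxy)benzyl]-4,5-dimethoxynaphthalene | COc1cccc2c(Cc3c(OCOC)cccc3O[C@H](C)CCl)ccc(OC)c12
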